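After 4.00 h at constant temperature, Saturday's flask had 69.7% of its solid electrophile left, on a nearly straight line. I read one quantity from it: the supply rate, a zero-order rate, meaning the solid that leaves per litre and hour, 2.27 mM h⁻¹. It is a reading and carries the scatter.

| setting | Saturday's | eta | beta | theta |
|---|---|---|---|---|
| solid electrophile | 0.030 M | 0.020 M | 0.020 M | 0.020 M |
| nucleophile | 1.3 equiv | 1.30 equiv | 1.70 equiv | 2.20 equiv |
| gas | 1 mM (held) | 1.0 mM (held) | 1.0 mM (held) | 1.0 mM (held) |
| remark | run made earlier |  |  |  |
| time |  | 10 h | 10 h | 10 h |

- Saturday's (time / h: solid electrophile / %, product / %): 0.333: 98.0, 3.3; 0.833: 93.9, 6.0; 1.50: 88.9, 11.1; 2.50: 80.6, 15.6; 4.00: 69.7, 29.5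

(readings scatter by 1 percentage point)

- the analysis behind the earlier runs scatters by 1 percentage point, standard deviation
- at the start none of the solid electrophile is in solution
- at the start none of the gas is in solution
- what has only dissolved of solid electrophile counts as not reacted

1. part of the solid electrophile that has reacted (what has only dissolved counts as not reacted) at the end, eta
2. part of the solid electrophile that has reacted (what has only dissolved counts as not reacted) at the end, beta
3. part of the solid electrophile that has reacted (what has only dissolved counts as not reacted) at the end, theta
4. what raising the equivalents of nucleophile from its lowest to its highest value here does to the part of the solid electrophile that has reacted (what has only dissolved counts as not reacted) (changes below 5 percentage points count as none) (no change / it falls / it rises)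

For whoever takes over: eta, beta and theta each start with 0.020 M of solid electrophile and none of it in solution, and they differ in nucleophile. I treat what has only dissolved as a small correction and reckon with the solid line. If the supply rate holds at this smaller charge, the solid lasts 8.80 h, so it should be out of each flask before the 10 h are over. Don't take a flask off before then, and leave the stirring and the gas as they are: by my reckoning solid stands until that time.

The forecast gives 95% for eta, 95% for beta and 95% for theta, each within 72% to 100%, with the trend no change, in its words “Extra nucleophile should change little.”

The flasks give 72.3% for eta, 88.5% for beta and 99.2% for theta: it rises, by 27 percentage points.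

    solid electrophile ⇌ electrophile, rate k1*(cs1 - [electrophile]) while solid is left; crystals form when [electrophile] > cs1 (solubility = 12.0 mM, k = 0.188 h⁻¹)
    nucleophile + acid set free ⇌ protonated nucleophile, settled at all times (K = 1.89 × 10⁵ L mol⁻¹)
    electrophile + nucleophile ⇌ acid set free + product (K = 0.785, k = 470 L mol⁻¹ h⁻¹)
    acid set free + free base ⇌ salt of the base, settled at all times (K = 30600 L mol⁻¹)
    gas ⇌ free base, rate k5*(csat - [free base]) (kL = 8.59 h⁻¹)

The supply rate leaves 43.3% of the solid in eta at 5.00 h, and the flask holds 45.2%. But dissolved is not reacted: at 10.0 h eta holds 26.3% as electrophile and 2.0% of its nucleophile free, partly because acid set free binds nucleophile, [protonated nucleophile] = 0.0110 M. The main reason for the rise is the difference in equivalents of nucleophile: at the equivalents of eta, theta gives 72.3%. With that association taken away, the gap from eta to theta shrinks from 27 points to 6.2 points.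

For a neighbour of eta with 0.034 M of solid electrophile at the same equivalents, the supply rate gives 66.8% of the charge dissolved in 10 h. The computed flask has 61.3% reacted and 35.3% still solid.

(The runs stem from a simulated flask for substances that don't exist, and the scatter is random.)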